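**Retrosynthetic overview**

1. Target 31 is menaquinone-8 with the second isoprene unit from the ring saturated, (7′R). Ring B (the quinone ring, C1–C4/C4a/C8a) is disconnected into pentacarbonyl[methoxy(phenyl)carbene]chromium 28 (ring A plus one carbonyl carbon), one CO ligand (the other carbonyl carbon) and the internal alkyne of enyne 24 (C2 and C3 with their CH3 and chain): a Dötz benzannulation with oxidative work-up. Ring A is bought as phenyllithium; ring B is the only ring formed, in the last step.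
2. Enabling feature: C2 and C3 of ring B carry two carbon substituents (CH3 and C1′H2), i.e. the two carbons of a 2-alkyne. Because ring A (C5–C8) is unsubstituted and C1 and C4 are both carbonyls, either orientation of alkyne uptake gives the same quinone after oxidation.
3. Enyne 24: the C1′–C(sp) bond is made by copper-catalysed propynylation of the C40 allylic bromide 22.
4. C40 chain: two allyl sulfone anion alkylations (C12′–C13′ and C20′–C21′) join farnesyl sulfone 17 (units 1–3), hydroxy sulfone 12 (units 4–5) and the chiral C15 bromide 9 (units 6–8). Both sulfonyl groups are removed in one hydride step.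
5. Bromide 9: C7′ comes from (S)-citronellyl bromide 1; unit 8 is built by propargyl homologation and zirconium-catalysed methylalumination (E-C2′=C3′); the terminal E-methyl group is oxidised with SeO2.

Key step: step 17

Remark: side-chain carbons are numbered C1′–C32′ from the ring and isoprene units 1–8 from the far end. Commercial 1, 10 and 16 are assumed to be of high enantiomeric and geometric purity.

**Route**

Step 1
Reactants: 1 (S)-citronellyl bromide, (6S)-8-bromo-2,6-dimethyloct-2-ene
Product: 3 (6R)-6,10-dimethylundec-9-en-1-yne, via silylalkyne 2 (not isolated)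
Conditions: 1-(trimethylsilyl)propyne, n-BuLi, THF, −78 → 0 °C; then 1, −78 °C → rt; then MeOH, K2CO3 (0.2 equiv), rt
Reagents that add atoms: 1-(trimethylsilyl)propyne, CC#C[Si](C)(C)C
Why: SN2 alkylation of the silyl-stabilised propargyl anion by a primary bromide, then base-catalysed methanolysis of the C–Si bond, is a standard three-carbon alkyne homologation; C7′ comes unchanged from 1 and its descriptor changes from S to R only because the CIP ranking of its two chain arms is reversed.

Step 2
Reactants: 3 (6R)-6,10-dimethylundec-9-en-1-yne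
Product: 6 (2E,7R)-3,7,11-trimethyldodeca-2,10-dien-1-ol, via alkenylalane 4 (not isolated), via lithium alkenylaluminate 5 (not isolated)
Conditions: Me3Al, Cp2ZrCl2 (0.25 equiv), CH2Cl2, 0 °C → rt; then n-BuLi, THF, −78 °C; (CH2O)n, −78 °C → rt
Reagents that add atoms: trimethylaluminium, C[Al](C)C; paraformaldehyde (as formaldehyde), C=O
Why: Negishi zirconium-catalysed methylalumination adds CH3 and Al syn across the terminal alkyne with Al on the terminal carbon, so trapping of the derived aluminate with formaldehyde should give the E-trisubstituted allylic alcohol (C2′=C3′) while the remote trisubstituted alkene stays inert.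

Step 3
Reactants: 6 (2E,7R)-3,7,11-trimethyldodeca-2,10-dien-1-ol
Product: 7 tert-butyl{[(2E,7R)-3,7,11-trimethyldodeca-2,10-dien-1-yl]oxy}diphenylsilane
Conditions: t-BuPh2SiCl, imidazole, DMF, rt
Reagents that add atoms: tert-butyl(chloro)diphenylsilane, CC(C)(C)[Si](Cl)(c1ccccc1)c1ccccc1
Why: standard silylation of a primary allylic alcohol gives an ether that withstands the oxidation, organolithium, hydride and zerovalent palladium steps that follow.

Step 4
Reactants: 7 silyl ether of 6
Product: 8 (2E,6R,10E)-12-[(tert-butyldiphenylsilyl)oxy]-2,6,10-trimethyldodeca-2,10-dien-1-ol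
Conditions: SeO2 (0.3 equiv), t-BuOOH, salicylic acid (0.1 equiv), CH2Cl2, 0 °C → rt
Reagents that add atoms: selenium dioxide (catalytic oxygen carrier), O=[Se]=O; tert-butyl hydroperoxide, CC(C)(C)OO
Why: Riley allylic oxidation (ene reaction, then 2,3-sigmatropic shift) should hydroxylate the E-methyl group of the terminal, more electron-rich isopropylidene unit, the C2′=C3′ alkene being deactivated by its allylic silyloxy group.

Step 5
Reactants: 8 C15 allylic alcohol
Product: 9 {[(2E,7R,10E)-12-bromo-3,7,11-trimethyldodeca-2,10-dien-1-yl]oxy}(tert-butyl)diphenylsilane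
Conditions: CBr4, PPh3, CH2Cl2, 0 °C
Reagents that add atoms: tetrabromomethane, BrC(Br)(Br)Br
Why: Appel bromination of a primary allylic alcohol under neutral conditions should proceed without allylic transposition and without loss of the silyl ether.

Step 6
Reactants: 10 geranyl bromide, (2E)-1-bromo-3,7-dimethylocta-2,6-diene
Product: 11 {[(2E)-3,7-dimethylocta-2,6-dien-1-yl]sulfonyl}benzene
Conditions: PhSO2Na, DMF, rt
Reagents that add atoms: sodium benzenesulfinate, [Na+].[O-]S(=O)c1ccccc1
Why: SN2 S-alkylation of the sulfinate at the primary allylic bromide gives the allyl sulfone with the E-alkene retained.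

Step 7
Reactants: 11 geranyl phenyl sulfone
Product: 12 (2E,6E)-2,6-dimethyl-8-(phenylsulfonyl)octa-2,6-dien-1-ol
Conditions: SeO2 (0.3 equiv), t-BuOOH, salicylic acid (0.1 equiv), CH2Cl2, 0 °C → rt
Reagents that add atoms: selenium dioxide (catalytic oxygen carrier), O=[Se]=O; tert-butyl hydroperoxide, CC(C)(C)OO
Why: Riley allylic oxidation at the E-methyl group of the terminal alkene, the alkene next to the electron-withdrawing sulfonyl group being deactivated.

Step 8
Reactants: 12 hydroxy sulfone; 9 C15 allylic bromide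
Product: 14 (2E,6E,10E,14R,18E)-20-[(tert-butyldiphenylsilyl)oxy]-2,6,10,14,18-pentamethyl-8-(phenylsulfonyl)icosa-2,6,10,18-tetraen-1-ol (both epimers at C8), via dilithiated sulfone 13 (not isolated)
Conditions: 12, n-BuLi (2.1 equiv), THF–DMPU, −78 °C; then 9, −78 → −40 °C; H2O
Reagents that add atoms: none
Why: Biellmann-type sulfone coupling: the α-sulfonyl allyl carbanion of the dianion is alkylated at its α-carbon by the allylic bromide far faster than the lithium alkoxide, forming C12′–C13′; the sulfone-bearing carbon forms without control, which is harmless because it becomes CH2 in step 12.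

Step 9
Reactants: 14 C25 hydroxy sulfone
Product: 15 tert-butyl{[(2E,7R,10E,14E,18E)-20-bromo-3,7,11,15,19-pentamethyl-13-(phenylsulfonyl)icosa-2,10,14,18-tetraen-1-yl]oxy}diphenylsilane
Conditions: CBr4, PPh3, CH2Cl2, 0 °C
Reagents that add atoms: tetrabromomethane, BrC(Br)(Br)Br
Why: Appel bromination of the primary allylic alcohol; the neutral medium leaves the acidic α-sulfonyl C–H and the silyl ether untouched.

Step 10
Reactants: 16 (2E,6E)-farnesyl bromide, (2E,6E)-1-bromo-3,7,11-trimethyldodeca-2,6,10-triene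
Product: 17 {[(2E,6E)-3,7,11-trimethyldodeca-2,6,10-trien-1-yl]sulfonyl}benzene
Conditions: PhSO2Na, DMF, rt
Reagents that add atoms: sodium benzenesulfinate, [Na+].[O-]S(=O)c1ccccc1
Why: SN2 S-alkylation of the sulfinate at the primary allylic bromide, as in step 6.

Step 11
Reactants: 17 farnesyl phenyl sulfone; 15 C25 allylic bromide
Product: 19 tert-butyl{[(2E,7R,10E,14E,18E,22E,26E)-3,7,11,15,19,23,27,31-octamethyl-13,21-bis(phenylsulfonyl)dotriaconta-2,10,14,18,22,26,30-heptaen-1-yl]oxy}diphenylsilane (epimers at C13 and C21), via lithiated sulfone 18 (not isolated)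
Conditions: 17, n-BuLi (1.05 equiv), THF, −78 °C; then 15, −78 → −40 °C
Reagents that add atoms: none
Why: second Biellmann-type alkylation of an α-sulfonyl allyl carbanion by a primary allylic bromide forms C20′–C21′; the low temperature should let alkylation outrun proton transfer from the internal sulfone of 15.

Step 12
Reactants: 19 bis-sulfone
Product: 20 tert-butyl{[(2E,7R,10E,14E,18E,22E,26E)-3,7,11,15,19,23,27,31-octamethyldotriaconta-2,10,14,18,22,26,30-heptaen-1-yl]oxy}diphenylsilane
Conditions: PdCl2(dppp) (0.1 equiv), LiBHEt3 (6 equiv), THF, 0 °C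
Reagents that add atoms: none
Why: palladium-catalysed hydride reduction of allylic sulfones: zerovalent palladium ionises each allylic C–S bond to a π-allyl complex and hydride is delivered to the less substituted terminus, so both sulfonyl groups should be replaced by hydrogen with the trisubstituted E-alkenes left in place and the allylic silyl ether untouched.

Step 13
Reactants: 20 C40 silyl ether
Product: 21 (2E,7R,10E,14E,18E,22E,26E)-3,7,11,15,19,23,27,31-octamethyldotriaconta-2,10,14,18,22,26,30-heptaen-1-ol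
Conditions: Bu4NF, THF, rt
Reagents that add atoms: none
Why: fluoride-induced cleavage of the silyl ether, with no effect on the polyene or on C7′.

Step 14
Reactants: 21 C40 allylic alcohol
Product: 22 (2E,7R,10E,14E,18E,22E,26E)-1-bromo-3,7,11,15,19,23,27,31-octamethyldotriaconta-2,10,14,18,22,26,30-heptaene
Conditions: CBr4, PPh3, CH2Cl2, 0 °C
Reagents that add atoms: tetrabromomethane, BrC(Br)(Br)Br
Why: Appel bromination of the primary allylic alcohol with retention of the E-C2′=C3′ alkene; the bromide is used without storage.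

Step 15
Reactants: 22 C40 allylic bromide; 23 1-propynylmagnesium bromide
Product: 24 (5E,10R,13E,17E,21E,25E,29E)-6,10,14,18,22,26,30,34-octamethylpentatriaconta-5,13,17,21,25,29,33-heptaen-2-yne
Conditions: CuCl (0.1 equiv), THF, 0 → 50 °C
Reagents that add atoms: none
Why: copper-catalysed cross-coupling of an alkynyl Grignard reagent with a primary allylic bromide at its unsubstituted α-carbon (SN2) should give the skipped 1,4-enyne with the E-alkene retained.

Step 16
Reactants: 25 chromium hexacarbonyl, Cr(CO)6; 26 phenyllithium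
Product: 28 pentacarbonyl[methoxy(phenyl)methylidene]chromium, via lithium acylchromate 27 (not isolated)
Conditions: PhLi, Et2O, 0 °C → rt; then Me3OBF4, CH2Cl2, 0 °C
Reagents that add atoms: trimethyloxonium tetrafluoroborate, C[O+](C)C.F[B-](F)(F)F
Why: Fischer carbene synthesis: the aryllithium adds to a CO ligand and the resulting acylmetalate is O-methylated by the oxonium salt.

Step 17
Reactants: 24 enyne; 28 carbene complex
Product: 31 2-methyl-3-[(2E,7R,10E,14E,18E,22E,26E)-3,7,11,15,19,23,27,31-octamethyldotriaconta-2,10,14,18,22,26,30-heptaen-1-yl]naphthalene-1,4-dione, via naphthol complex 29 (not isolated), via regioisomeric naphthol complex 30 (not isolated)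
Conditions: 28 (1.3 equiv), t-BuOMe, 50 °C, Ar; then (NH4)2Ce(NO3)6, MeCN–H2O, 0 °C
Reagents that add atoms: water, O
Why: Thermal loss of one CO from 28 lets the alkyne of 24 coordinate and insert into the Cr=C bond to give a vinylcarbene, a CO ligand inserts to give a chromium-bound vinylketene, 6π-electrocyclisation onto an ortho carbon of the phenyl group and tautomerisation give the Cr(CO)3-bound 4-methoxy-1-naphthols 29 and 30, and tetravalent cerium then removes the metal and oxidises the hydroquinone monomethyl ether to the quinone with loss of methanol. The closest known reaction type is the Dötz benzannulation of aryl(methoxy)carbene chromium complexes with internal alkynes followed by oxidative work-up, which is established for 2-alkynes carrying a skipped prenyl-type alkene and leads to vitamin K-type quinones. Ring B is the only ring closed, as a formal [3+2+1] benzannulation whose ring-closing event is a thermal 6π-electrocyclisation of the dienylketene; in the orientation that leads to 29 the carbene carbon becomes C4 and bonds to the chain-bearing C3 while the CO carbon becomes C1 and bonds to C2 and to the ortho carbon C8a, and the reverse orientation gives 30. No stereocentre is formed; C7′ and the six E-alkenes are spectators. The regiochemistry of alkyne insertion, expected to be poor for CH3 against CH2R, need not be controlled, because ring A is unsubstituted and both oxygen-bearing carbons end as carbonyls, so 29 and 30 give the same quinone. Chemoselectivity for the alkyne rests on the inertness of unactivated trisubstituted alkenes towards this carbene complex at 50 °C and on the 1,4-relationship of the alkyne and the nearest alkene, which rules out intramolecular cyclopropanation, while a short, cold cerium oxidation should spare the polyene.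

**Compound list**

1 | (S)-citronellyl bromide, (6S)-8-bromo-2,6-dimethyloct-2-ene | CC(C)=CCC[C@H](C)CCBr | starting material
2 | trimethyl[(6R)-6,10-dimethylundec-9-en-1-yn-1-yl]silane | CC(C)=CCC[C@H](C)CCCC#C[Si](C)(C)C | intermediate
3 | (6R)-6,10-dimethylundec-9-en-1-yne | CC(C)=CCC[C@H](C)CCCC#C | intermediate
4 | dimethyl[(1E,6R)-2,6,10-trimethylundeca-1,9-dien-1-yl]alumane | CC(C)=CCC[C@H](C)CCC/C(C)=C/[Al](C)C | intermediate
5 | lithium butyl(dimethyl)[(1E,6R)-2,6,10-trimethylundeca-1,9-dien-1-yl]aluminate | [Li+].CC(C)=CCC[C@H](C)CCC/C(C)=C/[Al-](C)(C)CCCC | intermediate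
6 | (2E,7R)-3,7,11-trimethyldodeca-2,10-dien-1-ol | CC(C)=CCC[C@H](C)CCC/C(C)=C/CO | intermediate
7 | tert-butyl{[(2E,7R)-3,7,11-trimethyldodeca-2,10-dien-1-yl]oxy}diphenylsilane | CC(C)=CCC[C@H](C)CCC/C(C)=C/CO[Si](c1ccccc1)(c1ccccc1)C(C)(C)C | intermediate
8 | (2E,6R,10E)-12-[(tert-butyldiphenylsilyl)oxy]-2,6,10-trimethyldodeca-2,10-dien-1-ol | OC/C(C)=C/CC[C@H](C)CCC/C(C)=C/CO[Si](c1ccccc1)(c1ccccc1)C(C)(C)C | intermediate
9 | {[(2E,7R,10E)-12-bromo-3,7,11-trimethyldodeca-2,10-dien-1-yl]oxy}(tert-butyl)diphenylsilane | BrC/C(C)=C/CC[C@H](C)CCC/C(C)=C/CO[Si](c1ccccc1)(c1ccccc1)C(C)(C)C | intermediate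
10 | geranyl bromide, (2E)-1-bromo-3,7-dimethylocta-2,6-diene | CC(C)=CCC/C(C)=C/CBr | starting material
11 | {[(2E)-3,7-dimethylocta-2,6-dien-1-yl]sulfonyl}benzene | CC(C)=CCC/C(C)=C/CS(=O)(=O)c1ccccc1 | intermediate
12 | (2E,6E)-2,6-dimethyl-8-(phenylsulfonyl)octa-2,6-dien-1-ol | OC/C(C)=C/CC/C(C)=C/CS(=O)(=O)c1ccccc1 | intermediate
13 | dilithium salt of 12 (alkoxide and α-sulfonyl carbanion) | [Li+].[Li+].[O-]C/C(C)=C/CC/C(C)=C/[CH-]S(=O)(=O)c1ccccc1 | intermediate
14 | (2E,6E,10E,14R,18E)-20-[(tert-butyldiphenylsilyl)oxy]-2,6,10,14,18-pentamethyl-8-(phenylsulfonyl)icosa-2,6,10,18-tetraen-1-ol, both epimers at C8 | OC/C(C)=C/CC/C(C)=C/C(C/C(C)=C/CC[C@H](C)CCC/C(C)=C/CO[Si](c1ccccc1)(c1ccccc1)C(C)(C)C)S(=O)(=O)c1ccccc1 | intermediate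
15 | tert-butyl{[(2E,7R,10E,14E,18E)-20-bromo-3,7,11,15,19-pentamethyl-13-(phenylsulfonyl)icosa-2,10,14,18-tetraen-1-yl]oxy}diphenylsilane, both epimers at C13 | BrC/C(C)=C/CC/C(C)=C/C(C/C(C)=C/CC[C@H](C)CCC/C(C)=C/CO[Si](c1ccccc1)(c1ccccc1)C(C)(C)C)S(=O)(=O)c1ccccc1 | intermediate
16 | (2E,6E)-farnesyl bromide, (2E,6E)-1-bromo-3,7,11-trimethyldodeca-2,6,10-triene | CC(C)=CCC/C(C)=C/CC/C(C)=C/CBr | starting material
17 | {[(2E,6E)-3,7,11-trimethyldodeca-2,6,10-trien-1-yl]sulfonyl}benzene | CC(C)=CCC/C(C)=C/CC/C(C)=C/CS(=O)(=O)c1ccccc1 | intermediate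
18 | lithium salt of 17 (α-sulfonyl carbanion) | [Li+].CC(C)=CCC/C(C)=C/CC/C(C)=C/[CH-]S(=O)(=O)c1ccccc1 | intermediate
19 | tert-butyl{[(2E,7R,10E,14E,18E,22E,26E)-3,7,11,15,19,23,27,31-octamethyl-13,21-bis(phenylsulfonyl)dotriaconta-2,10,14,18,22,26,30-heptaen-1-yl]oxy}diphenylsilane, epimers at C13 and C21 | CC(C)=CCC/C(C)=C/CC/C(C)=C/C(C/C(C)=C/CC/C(C)=C/C(C/C(C)=C/CC[C@H](C)CCC/C(C)=C/CO[Si](c1ccccc1)(c1ccccc1)C(C)(C)C)S(=O)(=O)c1ccccc1)S(=O)(=O)c1ccccc1 | intermediate
20 | tert-butyl{[(2E,7R,10E,14E,18E,22E,26E)-3,7,11,15,19,23,27,31-octamethyldotriaconta-2,10,14,18,22,26,30-heptaen-1-yl]oxy}diphenylsilane | CC(C)=CCC/C(C)=C/CC/C(C)=C/CC/C(C)=C/CC/C(C)=C/CC/C(C)=C/CC[C@H](C)CCC/C(C)=C/CO[Si](c1ccccc1)(c1ccccc1)C(C)(C)C | intermediate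
21 | (2E,7R,10E,14E,18E,22E,26E)-3,7,11,15,19,23,27,31-octamethyldotriaconta-2,10,14,18,22,26,30-heptaen-1-ol | CC(C)=CCC/C(C)=C/CC/C(C)=C/CC/C(C)=C/CC/C(C)=C/CC/C(C)=C/CC[C@H](C)CCC/C(C)=C/CO | intermediate
22 | (2E,7R,10E,14E,18E,22E,26E)-1-bromo-3,7,11,15,19,23,27,31-octamethyldotriaconta-2,10,14,18,22,26,30-heptaene | CC(C)=CCC/C(C)=C/CC/C(C)=C/CC/C(C)=C/CC/C(C)=C/CC/C(C)=C/CC[C@H](C)CCC/C(C)=C/CBr | intermediate
23 | 1-propynylmagnesium bromide | CC#C[Mg]Br | starting material
24 | (5E,10R,13E,17E,21E,25E,29E)-6,10,14,18,22,26,30,34-octamethylpentatriaconta-5,13,17,21,25,29,33-heptaen-2-yne | CC(C)=CCC/C(C)=C/CC/C(C)=C/CC/C(C)=C/CC/C(C)=C/CC/C(C)=C/CC[C@H](C)CCC/C(C)=C/CC#CC | intermediate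
25 | chromium hexacarbonyl | O=C=[Cr](=C=O)(=C=O)(=C=O)(=C=O)=C=O | starting material
26 | phenyllithium | [Li]c1ccccc1 | starting material
27 | lithium pentacarbonyl[oxido(phenyl)methylidene]chromate | [Li+].[O-]C(c1ccccc1)=[Cr](=C=O)(=C=O)(=C=O)(=C=O)=C=O | intermediate
28 | pentacarbonyl[methoxy(phenyl)methylidene]chromium | COC(c1ccccc1)=[Cr](=C=O)(=C=O)(=C=O)(=C=O)=C=O | intermediate
29 | tricarbonyl{η6-4-methoxy-2-methyl-3-[(2E,7R,10E,14E,18E,22E,26E)-3,7,11,15,19,23,27,31-octamethyldotriaconta-2,10,14,18,22,26,30-heptaen-1-yl]naphthalen-1-ol}chromium (metal on the oxygenated ring) | CC(C)=CCC/C(C)=C/CC/C(C)=C/CC/C(C)=C/CC/C(C)=C/CC/C(C)=C/CC[C@H](C)CCC/C(C)=C/Cc1c(C)c(O)c2ccccc2c1OC.O=C=[Cr](=C=O)=C=O | intermediate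
30 | tricarbonyl{η6-4-methoxy-3-methyl-2-[(2E,7R,10E,14E,18E,22E,26E)-3,7,11,15,19,23,27,31-octamethyldotriaconta-2,10,14,18,22,26,30-heptaen-1-yl]naphthalen-1-ol}chromium (metal on the oxygenated ring) | CC(C)=CCC/C(C)=C/CC/C(C)=C/CC/C(C)=C/CC/C(C)=C/CC/C(C)=C/CC[C@H](C)CCC/C(C)=C/Cc1c(C)c(OC)c2ccccc2c1O.O=C=[Cr](=C=O)=C=O | intermediate
31 | 2-methyl-3-[(2E,7R,10E,14E,18E,22E,26E)-3,7,11,15,19,23,27,31-octamethyldotriaconta-2,10,14,18,22,26,30-heptaen-1-yl]naphthalene-1,4-dione | CC(C)=CCC/C(C)=C/CC/C(C)=C/CC/C(C)=C/CC/C(C)=C/CC/C(C)=C/CC[C@H](C)CCC/C(C)=C/CC1=C(C)C(=O)c2ccccc2C1=O | target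

**Step count and risks**

Total step count: 17. Longest linear sequence: 13 steps (steps 1–5, 8, 9, 11–15 and 17).

Steps most likely to fail:

Step 17. The vinylcarbene and vinylketene intermediates may be diverted into cyclobutenone, indene or furan products instead of the naphthol, and the polyene may suffer oxidative degradation during the cerium work-up. The fallback abandons the benzannulation and attaches a preformed naphthalene to the chain; it sets out from bromide 22 and comes back at target 31. Commercial menadione is reduced and methylated (Na2S2O4; then Me2SO4, KOH) to 1,4-dimethoxy-2-methylnaphthalene F1. This is brominated (Br2, CH2Cl2, 0 °C) to 2-bromo-1,4-dimethoxy-3-methylnaphthalene F2 and converted with Mg in THF into (1,4-dimethoxy-3-methylnaphthalen-2-yl)magnesium bromide F3. Copper-catalysed (CuBr·SMe2) SN2 allylation of F3 with 22 should give 1,4-dimethoxy-2-methyl-3-[(2E,7R,10E,14E,18E,22E,26E)-3,7,11,15,19,23,27,31-octamethyldotriaconta-2,10,14,18,22,26,30-heptaen-1-yl]naphthalene F4. Oxidative demethylation with (NH4)2Ce(NO3)6 in MeCN–H2O at 0 °C then gives 31.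

Step 11. Proton transfer from the tertiary α-sulfonyl C–H of 15 to carbanion 18 may compete with alkylation and lead to scrambled alkylation or elimination. The fallback removes the first sulfonyl group before the second coupling; it sets out from 14 and comes back at 20. Reduction of 14 with PdCl2(dppp)/LiBHEt3 should give (2E,6E,10E,14R,18E)-20-[(tert-butyldiphenylsilyl)oxy]-2,6,10,14,18-pentamethylicosa-2,6,10,18-tetraen-1-ol F5. Appel bromination gives tert-butyl{[(2E,7R,10E,14E,18E)-20-bromo-3,7,11,15,19-pentamethylicosa-2,10,14,18-tetraen-1-yl]oxy}diphenylsilane F6. Alkylation of 18 with F6 gives the mono-sulfone tert-butyl{[(2E,7R,10E,14E,18E,22E,26E)-3,7,11,15,19,23,27,31-octamethyl-21-(phenylsulfonyl)dotriaconta-2,10,14,18,22,26,30-heptaen-1-yl]oxy}diphenylsilane F7. A second PdCl2(dppp)/LiBHEt3 reduction then gives 20.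

Step 4. Over-oxidation to the enal and competing oxidation at internal allylic methylene groups may leave little of the E-allylic alcohol. The fallback cleaves the terminal alkene and rebuilds it by olefination; it sets out from 7 and comes back at 8. Epoxidation of the more electron-rich terminal alkene (m-CPBA, CH2Cl2, −20 °C) gives tert-butyl{[(2E,7R)-9-(3,3-dimethyloxiran-2-yl)-3,7-dimethylnon-2-en-1-yl]oxy}diphenylsilane F8. Cleavage with H5IO6 in aqueous THF gives (4R,8E)-10-[(tert-butyldiphenylsilyl)oxy]-4,8-dimethyldec-8-enal F9. E-selective Wittig reaction with Ph3P=C(CH3)CO2Et gives ethyl (2E,6R,10E)-12-[(tert-butyldiphenylsilyl)oxy]-2,6,10-trimethyldodeca-2,10-dienoate F10. Reduction with (i-Bu)2AlH at −78 °C then gives 8.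

Further compounds
F1 | step 17 | 1,4-dimethoxy-2-methylnaphthalene | COc1cc(C)c(OC)c2ccccc12
F2 | step 17 | 2-bromo-1,4-dimethoxy-3-methylnaphthalene | COc1c(C)c(Br)c(OC)c2ccccc12
F3 | step 17 | (1,4-dimethoxy-3-methylnaphthalen-2-yl)magnesium bromide | COc1c(C)c([Mg]Br)c(OC)c2ccccc12
F4 | step 17 | 1,4-dimethoxy-2-methyl-3-[(2E,7R,10E,14E,18E,22E,26E)-3,7,11,15,19,23,27,31-octamethyldotriaconta-2,10,14,18,22,26,30-heptaen-1-yl]naphthalene | CC(C)=CCC/C(C)=C/CC/C(C)=C/CC/C(C)=C/CC/C(C)=C/CC/C(C)=C/CC[C@H](C)CCC/C(C)=C/Cc1c(C)c(OC)c2ccccc2c1OC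
F5 | step 11 | (2E,6E,10E,14R,18E)-20-[(tert-butyldiphenylsilyl)oxy]-2,6,10,14,18-pentamethylicosa-2,6,10,18-tetraen-1-ol | OC/C(C)=C/CC/C(C)=C/CC/C(C)=C/CC[C@H](C)CCC/C(C)=C/CO[Si](c1ccccc1)(c1ccccc1)C(C)(C)C
F6 | step 11 | tert-butyl{[(2E,7R,10E,14E,18E)-20-bromo-3,7,11,15,19-pentamethylicosa-2,10,14,18-tetraen-1-yl]oxy}diphenylsilane | BrC/C(C)=C/CC/C(C)=C/CC/C(C)=C/CC[C@H](C)CCC/C(C)=C/CO[Si](c1ccccc1)(c1ccccc1)C(C)(C)C
F7 | step 11 | tert-butyl{[(2E,7R,10E,14E,18E,22E,26E)-3,7,11,15,19,23,27,31-octamethyl-21-(phenylsulfonyl)dotriaconta-2,10,14,18,22,26,30-heptaen-1-yl]oxy}diphenylsilane | CC(C)=CCC/C(C)=C/CC/C(C)=C/C(C/C(C)=C/CC/C(C)=C/CC/C(C)=C/CC[C@H](C)CCC/C(C)=C/CO[Si](c1ccccc1)(c1ccccc1)C(C)(C)C)S(=O)(=O)c1ccccc1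
F8 | step 4 | tert-butyl{[(2E,7R)-9-(3,3-dimethyloxiran-2-yl)-3,7-dimethylnon-2-en-1-yl]oxy}diphenylsilane | CC1(C)OC1CC[C@H](C)CCC/C(C)=C/CO[Si](c1ccccc1)(c1ccccc1)C(C)(C)C
F9 | step 4 | (4R,8E)-10-[(tert-butyldiphenylsilyl)oxy]-4,8-dimethyldec-8-enal | O=CCC[C@H](C)CCC/C(C)=C/CO[Si](c1ccccc1)(c1ccccc1)C(C)(C)C
F10 | step 4 | ethyl (2E,6R,10E)-12-[(tert-butyldiphenylsilyl)oxy]-2,6,10-trimethyldodeca-2,10-dienoate | CCOC(=O)/C(C)=C/CC[C@H](C)CCC/C(C)=C/CO[Si](c1ccccc1)(c1ccccc1)C(C)(C)C
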